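The route rests on cutting ring C at C4–C4a and C2–C3. The C4a=C8a–O1–C2 array (ring A carbon, its oxygen and the benzylic carbon next to ring B) is a latent cationic 2-oxadiene: hydride abstraction from a ring-A aryl 3,4-dibenzyloxybenzyl ether gives an O-aryl oxocarbenium ion. A chiral-phosphate-paired oxa-Povarov [4+2] reaction with an (E)-2-(phenylsulfanyl)vinyl ester of the protected (S)-side-chain acid then forms both bonds, sets C2 and C3, and delivers the complete ester in one operation. Sulfur reverses the normal enol-ester regiochemistry and is removed afterwards; ring A carries carbonates to keep it from competing as a nucleophile. One hydrogenolysis finishes the synthesis.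

Key step: step 9

Remark on the chemistry: phloroglucinol, [3,4-bis(benzyloxy)phenyl]methanol, 3,4-bis(benzyloxy)benzyl chloride, methyl acetoacetate and 2-(phenylsulfanyl)ethanol are taken as commercial; in step 9 the (R)-phosphoric acid is written as the working choice, and its equally available antipode is used instead if experiment shows that it is the one delivering the (2R,3S) core.

Step 1
Reactants: 1 phloroglucinol (benzene-1,3,5-triol)
Product: 2 3,5-bis{[(benzyloxy)carbonyl]oxy}phenol
Conditions: CbzCl (2 equiv), pyridine, THF, −20 → 0 °C; chromatographic separation from mono- and triscarbonate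
Reagents that add atoms: benzyl chloroformate O=C(Cl)OCc1ccccc1
Why: Acylation of phenolic OH groups by a chloroformate (carbonate formation) is reliable, the statistical biscarbonate is separated from its lower and higher homologues, and the two electron-poor carbonate groups are what later keep ring A from acting as an intermolecular Friedel–Crafts nucleophile.

Step 2
Reactants: 2 3,5-bis{[(benzyloxy)carbonyl]oxy}phenol; 3 [3,4-bis(benzyloxy)phenyl]methanol
Product: 4 3,5-bis{[(benzyloxy)carbonyl]oxy}phenyl 3,4-bis(benzyloxy)benzyl ether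
Conditions: PPh3, DIAD, THF, 0 °C → rt
Reagents that add atoms: none
Why: Mitsunobu etherification couples the acidic phenol with the primary benzylic alcohol under neutral conditions, which avoids the carbonate scrambling and C-benzylation that a basic Williamson alkylation would risk.

Step 3
Reactants: 5 methyl acetoacetate; 6 3,4-bis(benzyloxy)benzyl chloride
Product: 7 methyl 5-[3,4-bis(benzyloxy)phenyl]-3-oxopentanoate
Conditions: NaH, THF, 0 °C; n-BuLi, 0 °C; then 6, 0 °C → rt; aq HCl
Reagents that add atoms: none
Why: Alkylation of the acetoacetate dianion takes place at the more basic terminal (γ) carbanion, so the benzylic chloride is attached at the methyl carbon and the β-keto ester is kept.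

Step 4
Reactants: 7 methyl 5-[3,4-bis(benzyloxy)phenyl]-3-oxopentanoate
Product: 8 methyl (3S)-5-[3,4-bis(benzyloxy)phenyl]-3-hydroxypentanoate
Conditions: H2 (10 atm), RuCl2[(S)-BINAP] (0.5 mol %; BINAP = 2,2'-bis(diphenylphosphino)-1,1'-binaphthyl), MeOH, 50 °C
Reagents that add atoms: none
Why: Noyori asymmetric hydrogenation of a β-keto ester, in which the ester carbonyl chelates ruthenium and the (S)-BINAP ligand directs hydride to the face that gives the (S)-alcohol (the same sense as acetoacetate to (S)-3-hydroxybutanoate, the substituent priorities being analogous), while aryl benzyl ethers are inert to this catalyst.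

Step 5
Reactants: 8 methyl (3S)-5-[3,4-bis(benzyloxy)phenyl]-3-hydroxypentanoate
Product: 9 methyl (3S)-3-(benzyloxy)-5-[3,4-bis(benzyloxy)phenyl]pentanoate
Conditions: BnOC(=NH)CCl3, TfOH (cat.), CH2Cl2/cyclohexane, 0 °C → rt
Reagents that add atoms: benzyl 2,2,2-trichloroacetimidate N=C(OCc1ccccc1)C(Cl)(Cl)Cl
Why: Acid-catalysed O-benzylation with the trichloroacetimidate protects the β-hydroxyl without base, so neither retro-aldol cleavage nor β-elimination can touch the stereocentre, and the free OH would otherwise be oxidised under the Corey–Kim-like conditions of step 8 and trap cations in step 9.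

Step 6
Reactants: 9 methyl (3S)-3-(benzyloxy)-5-[3,4-bis(benzyloxy)phenyl]pentanoate
Product: 10 (3S)-3-(benzyloxy)-5-[3,4-bis(benzyloxy)phenyl]pentanoic acid
Conditions: LiOH, THF/MeOH/H2O, rt; then 1 M HCl
Reagents that add atoms: lithium hydroxide [Li+].[OH-]
Why: Saponification of a methyl ester with LiOH at room temperature leaves the benzyl ethers and the stereocentre untouched.

Step 7
Reactants: 10 (3S)-3-(benzyloxy)-5-[3,4-bis(benzyloxy)phenyl]pentanoic acid; 11 2-(phenylsulfanyl)ethanol
Product: 12 2-(phenylsulfanyl)ethyl (3S)-3-(benzyloxy)-5-[3,4-bis(benzyloxy)phenyl]pentanoate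
Conditions: DCC, DMAP (cat.), CH2Cl2, 0 °C → rt
Reagents that add atoms: none
Why: Steglich esterification (carbodiimide activation with acyl transfer by DMAP) joins the acid to the primary alcohol, and the thioether is inert to these conditions.

Step 8
Reactants: 12 2-(phenylsulfanyl)ethyl (3S)-3-(benzyloxy)-5-[3,4-bis(benzyloxy)phenyl]pentanoate
Product: 14 (E)-2-(phenylsulfanyl)ethenyl (3S)-3-(benzyloxy)-5-[3,4-bis(benzyloxy)phenyl]pentanoate, via alpha-chloro sulfide 13 (not isolated)
Conditions: NCS, CH2Cl2, 0 °C → rt; then i-Pr2NEt, 40 °C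
Reagents that add atoms: none
Why: Chlorination of the sulfide by NCS gives the α-chloro sulfide at the only alkyl carbon next to sulfur (a Pummerer-type process) and base-induced loss of HCl then gives the vinyl sulfide, the (E)-isomer being expected from anti elimination through the conformer that keeps the acyloxy and phenylsulfanyl groups apart, with any (Z)-isomer removed by chromatography.

Step 9
Reactants: 4 3,5-bis{[(benzyloxy)carbonyl]oxy}phenyl 3,4-bis(benzyloxy)benzyl ether; 14 (E)-2-(phenylsulfanyl)ethenyl (3S)-3-(benzyloxy)-5-[3,4-bis(benzyloxy)phenyl]pentanoate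
Product: 17 (2R,3R,4R)-5,7-bis{[(benzyloxy)carbonyl]oxy}-2-[3,4-bis(benzyloxy)phenyl]-4-(phenylsulfanyl)chroman-3-yl (3S)-3-(benzyloxy)-5-[3,4-bis(benzyloxy)phenyl]pentanoate, via aryl oxocarbenium ion 15 (not isolated), via thionium ion 16 (not isolated)
Conditions: 4, DDQ (1.05 equiv), 4 Å MS, CH2Cl2, 0 °C → rt until 4 is consumed; then −40 °C, 14 (2 equiv) and (R)-3,3'-bis(2,4,6-triisopropylphenyl)-1,1'-binaphthyl-2,2'-diyl hydrogen phosphate (10 mol %), −40 → −20 °C
Reagents that add atoms: none
Why: Proposed new method: DDQ abstracts hydride from the ArO–CH2 group of 4 (a 3,4-dialkoxybenzyl ether) to give the (E)-O-aryl oxocarbenium ion 15, a cationic 2-oxadiene made of C4a=C8a–O1=C2, which after ion exchange to the chiral phosphate is attacked at C2 by the acyloxy-bearing carbon of 14 to form C2–C3 and thionium ion 16, and C4a of ring A then closes ring C by 6-exo-trig Friedel–Crafts attack on the thionium carbon (C4–C4a), so that the whole is a stepwise inverse-electron-demand [4+2] cycloaddition that releases the acid again. The closest known reaction types are the Lewis-acid-promoted oxa-Povarov reaction of O-aryl oxocarbenium ions with alkenes, the Povarov reaction of N-aryl iminium ions with vinyl sulfides and its chiral-phosphoric-acid-catalysed version with enecarbamates, and the DDQ-mediated generation of oxocarbenium ions from electron-rich benzylic ethers for C–C bond formation; new are their combination on a β-acyloxy vinyl sulfide and counter-anion control of an acyclic O-aryl oxocarbenium ion. Regioselectivity is secured by sulfur being a far better cation-stabilising donor than the acyloxy oxygen (so the new C–C bond goes to the O-bearing carbon), and by the symmetry of ring A, whose two ortho positions are equivalent. C2 and C3 are created together in the C–C bond-forming transition state: as in Povarov reactions (2,4-cis adducts) the donor heteroatom should sit endo under the oxadienyl cation, which with the (E)-alkene places the acyloxy group exo and gives the 2,3-trans relation (C4 comes out 3,4-trans but is erased in step 10), while the absolute sense at C2 and C3 is imposed by the chiral phosphate of the contact ion pair, the side-chain (S)-centre being too remote to matter. Chemoselectivity needs 15 to be captured by the alkene and not by an aromatic ring, which is why ring A carries carbonates (a poor intermolecular nucleophile that still closes the ring intramolecularly) and why DDQ is consumed before the oxidisable vinyl sulfide is added. Because 14 is a single enantiomer, adducts from the other face are diastereomers and are removed by chromatography.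

Step 10
Reactants: 17 (2R,3R,4R)-5,7-bis{[(benzyloxy)carbonyl]oxy}-2-[3,4-bis(benzyloxy)phenyl]-4-(phenylsulfanyl)chroman-3-yl (3S)-3-(benzyloxy)-5-[3,4-bis(benzyloxy)phenyl]pentanoate
Product: 18 (2R,3S)-5,7-bis{[(benzyloxy)carbonyl]oxy}-2-[3,4-bis(benzyloxy)phenyl]chroman-3-yl (3S)-3-(benzyloxy)-5-[3,4-bis(benzyloxy)phenyl]pentanoate
Conditions: Bu3SnH, AIBN (cat.), toluene, 100 °C; aq KF work-up
Reagents that add atoms: none
Why: Radical desulfurisation, in which the tributylstannyl radical attacks sulfur, the weak benzylic C4–S bond breaks to a benzylic radical that takes hydrogen from Bu3SnH, so that C4 becomes CH2 while C2 and C3 (not involved) keep their configuration and the carbonates and benzyl ethers survive.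

Step 11
Reactants: 18 (2R,3S)-5,7-bis{[(benzyloxy)carbonyl]oxy}-2-[3,4-bis(benzyloxy)phenyl]chroman-3-yl (3S)-3-(benzyloxy)-5-[3,4-bis(benzyloxy)phenyl]pentanoate
Product: 19 phylloflavan, (2R,3S)-2-(3,4-dihydroxyphenyl)-5,7-dihydroxychroman-3-yl (3S)-5-(3,4-dihydroxyphenyl)-3-hydroxypentanoate
Conditions: H2 (1 atm), Pd(OH)2/C, THF/MeOH, rt
Reagents that add atoms: none
Why: Catalytic hydrogenolysis cleaves the five benzyl ethers and the two benzyl carbonates (which lose CO2) in one operation, whereas the C3 ester and the C2–O1 bond of the flavan are known to survive these neutral conditions, so no stereocentre is touched.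

Compound list
1 | phloroglucinol (benzene-1,3,5-triol) | Oc1cc(O)cc(O)c1 | starting material
2 | 3,5-bis{[(benzyloxy)carbonyl]oxy}phenol | Oc1cc(OC(=O)OCc2ccccc2)cc(OC(=O)OCc2ccccc2)c1 | intermediate
3 | [3,4-bis(benzyloxy)phenyl]methanol | OCc1ccc(OCc2ccccc2)c(OCc2ccccc2)c1 | starting material
4 | 3,5-bis{[(benzyloxy)carbonyl]oxy}phenyl 3,4-bis(benzyloxy)benzyl ether | O=C(OCc1ccccc1)Oc1cc(OCc2ccc(OCc3ccccc3)c(OCc3ccccc3)c2)cc(OC(=O)OCc2ccccc2)c1 | intermediate
5 | methyl acetoacetate | COC(=O)CC(C)=O | starting material
6 | 3,4-bis(benzyloxy)benzyl chloride | ClCc1ccc(OCc2ccccc2)c(OCc2ccccc2)c1 | starting material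
7 | methyl 5-[3,4-bis(benzyloxy)phenyl]-3-oxopentanoate | COC(=O)CC(=O)CCc1ccc(OCc2ccccc2)c(OCc2ccccc2)c1 | intermediate
8 | methyl (3S)-5-[3,4-bis(benzyloxy)phenyl]-3-hydroxypentanoate | COC(=O)C[C@@H](O)CCc1ccc(OCc2ccccc2)c(OCc2ccccc2)c1 | intermediate
9 | methyl (3S)-3-(benzyloxy)-5-[3,4-bis(benzyloxy)phenyl]pentanoate | COC(=O)C[C@@H](OCc1ccccc1)CCc1ccc(OCc2ccccc2)c(OCc2ccccc2)c1 | intermediate
10 | (3S)-3-(benzyloxy)-5-[3,4-bis(benzyloxy)phenyl]pentanoic acid | OC(=O)C[C@@H](OCc1ccccc1)CCc1ccc(OCc2ccccc2)c(OCc2ccccc2)c1 | intermediate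
11 | 2-(phenylsulfanyl)ethanol | OCCSc1ccccc1 | starting material
12 | 2-(phenylsulfanyl)ethyl (3S)-3-(benzyloxy)-5-[3,4-bis(benzyloxy)phenyl]pentanoate | O=C(C[C@@H](OCc1ccccc1)CCc1ccc(OCc2ccccc2)c(OCc2ccccc2)c1)OCCSc1ccccc1 | intermediate
13 | 2-chloro-2-(phenylsulfanyl)ethyl (3S)-3-(benzyloxy)-5-[3,4-bis(benzyloxy)phenyl]pentanoate (alpha-chloro sulfide, both epimers at the CHCl carbon, not isolated) | O=C(C[C@@H](OCc1ccccc1)CCc1ccc(OCc2ccccc2)c(OCc2ccccc2)c1)OCC(Cl)Sc1ccccc1 | intermediate
14 | (E)-2-(phenylsulfanyl)ethenyl (3S)-3-(benzyloxy)-5-[3,4-bis(benzyloxy)phenyl]pentanoate | O=C(C[C@@H](OCc1ccccc1)CCc1ccc(OCc2ccccc2)c(OCc2ccccc2)c1)O/C=C/Sc1ccccc1 | intermediate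
15 | (E)-O-aryl oxocarbenium ion from 4 by loss of hydride at the ArO–CH2 carbon (not isolated) | O=C(OCc1ccccc1)Oc1cc(/[O+]=C/c2ccc(OCc3ccccc3)c(OCc3ccccc3)c2)cc(OC(=O)OCc2ccccc2)c1 | intermediate
16 | thionium ion after C2–C3 bond formation, open chain with C2 and C3 as in 17 (not isolated) | O=C(C[C@@H](OCc1ccccc1)CCc1ccc(OCc2ccccc2)c(OCc2ccccc2)c1)O[C@@H](C=[S+]c1ccccc1)[C@@H](c1ccc(OCc2ccccc2)c(OCc2ccccc2)c1)Oc1cc(OC(=O)OCc2ccccc2)cc(OC(=O)OCc2ccccc2)c1 | intermediate
17 | (2R,3R,4R)-5,7-bis{[(benzyloxy)carbonyl]oxy}-2-[3,4-bis(benzyloxy)phenyl]-4-(phenylsulfanyl)chroman-3-yl (3S)-3-(benzyloxy)-5-[3,4-bis(benzyloxy)phenyl]pentanoate (2,3-trans and 3,4-trans) | O=C(C[C@@H](OCc1ccccc1)CCc1ccc(OCc2ccccc2)c(OCc2ccccc2)c1)O[C@H]1[C@H](Sc2ccccc2)c2c(OC(=O)OCc3ccccc3)cc(OC(=O)OCc3ccccc3)cc2O[C@@H]1c1ccc(OCc2ccccc2)c(OCc2ccccc2)c1 | intermediate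
18 | (2R,3S)-5,7-bis{[(benzyloxy)carbonyl]oxy}-2-[3,4-bis(benzyloxy)phenyl]chroman-3-yl (3S)-3-(benzyloxy)-5-[3,4-bis(benzyloxy)phenyl]pentanoate | O=C(C[C@@H](OCc1ccccc1)CCc1ccc(OCc2ccccc2)c(OCc2ccccc2)c1)O[C@H]1Cc2c(OC(=O)OCc3ccccc3)cc(OC(=O)OCc3ccccc3)cc2O[C@@H]1c1ccc(OCc2ccccc2)c(OCc2ccccc2)c1 | intermediate
19 | phylloflavan, (2R,3S)-2-(3,4-dihydroxyphenyl)-5,7-dihydroxychroman-3-yl (3S)-5-(3,4-dihydroxyphenyl)-3-hydroxypentanoate | O=C(C[C@@H](O)CCc1ccc(O)c(O)c1)O[C@H]1Cc2c(O)cc(O)cc2O[C@@H]1c1ccc(O)c(O)c1 | target

Total step count: 11. Longest linear sequence: 9 steps (steps 3 to 11, from methyl acetoacetate and the benzylic chloride).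

Steps most likely to fail

1. Step 9 (Proposed new method). The phosphate counter-anion may discriminate the two faces of the oxocarbenium ion only weakly. The endo/exo preference may be opposite to the expected one, which would give the 2,3-cis core. The cation may be captured by an aromatic ring, or the thionium ion may lose a proton before the carbonate-bearing ring A closes. The vinyl sulfide may be consumed by charge transfer if DDQ is still present. The fallback uses known chemistry only, sets out from acid 10 and comes back to the route at target 19. Commercial (+)-catechin, which already holds the (2R,3S) centres, is benzylated on its four phenolic oxygens (BnBr, K2CO3, DMF) to 5,7,3',4'-tetra-O-benzyl-(+)-catechin F1. Steglich esterification of the 3-OH of F1 with 10 (DCC, DMAP, CH2Cl2) should give the heptabenzyl ester F2, and hydrogenolysis of F2 (H2, Pd(OH)2/C, THF/MeOH) would give 19.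

2. Step 8. The dehydrochlorination may give poor control of alkene geometry, on which the 2,3-trans outcome of step 9 depends. The enol ester may transfer its acyl group to the base, and the catechol ring may be chlorinated in competition. The fallback sets out from acid 10 and comes back at 14. Ethynyl phenyl sulfide is hydroborated with pinacolborane (Cp2ZrHCl cat., syn addition) to (E)-2-(phenylsulfanyl)ethenylboronic acid pinacol ester F3. Chan–Lam coupling of 10 with F3 (Cu(OAc)2, DMAP, 4 Å MS, air, CH2Cl2, rt) forms the enol ester C–O bond with retention of the alkene geometry and should give 14 as the (E)-isomer only.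

3. Step 10. Homolysis of the C4–S bond may be sluggish, and tin or sulfur residues may later poison the palladium catalyst of step 11. The fallback sets out from 17 and comes back at 18. Hydrogenolytic desulfurisation on a metal surface replaces the radical chain: Raney nickel (deactivated by boiling in acetone), THF, rt, the conditions long used for 4-thio-substituted flavan-3-ols. Any benzyl group lost here would in any case be removed in step 11. This fallback makes no new compound (F0).

Further compounds
F1 | step 9 | 5,7,3',4'-tetra-O-benzyl-(+)-catechin, (2R,3S)-5,7-bis(benzyloxy)-2-[3,4-bis(benzyloxy)phenyl]chroman-3-ol | O[C@H]1Cc2c(OCc3ccccc3)cc(OCc3ccccc3)cc2O[C@@H]1c1ccc(OCc2ccccc2)c(OCc2ccccc2)c1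
F2 | step 9 | (2R,3S)-5,7-bis(benzyloxy)-2-[3,4-bis(benzyloxy)phenyl]chroman-3-yl (3S)-3-(benzyloxy)-5-[3,4-bis(benzyloxy)phenyl]pentanoate | O=C(C[C@@H](OCc1ccccc1)CCc1ccc(OCc2ccccc2)c(OCc2ccccc2)c1)O[C@H]1Cc2c(OCc3ccccc3)cc(OCc3ccccc3)cc2O[C@@H]1c1ccc(OCc2ccccc2)c(OCc2ccccc2)c1
F3 | step 8 | (E)-2-(phenylsulfanyl)ethenylboronic acid pinacol ester | CC1(C)OB(/C=C/Sc2ccccc2)OC1(C)C
F0 | step 10 | none | none
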